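The oxolane ring (O1; C2 bearing the 4-hydroxyphenyl group; C3 bearing C9H2OAc; C4 bearing the carbinol carbon Cα; C5H2) is cut at O1–C2 and C3–C4. The cut exploits the O1–C5–C4 segment, which is the alkoxide/allyl cation pair latent in a vinyl oxirane, and C2=C3, the double bond of an arylidene malonate. A single palladium-catalysed formal [3+2] annulation closes the ring, makes both bonds and sets C2 and C4 (cis) from racemic oxirane. That oxirane carries a 1-(4-methoxyphenyl)ethenyl group as a masked Cα ketone. The malonate carries the phenol as its benzyl ether. C3 follows by equilibration, Cα by chelate-controlled reduction.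

Key step: step 4

Assumption: the sense of induction of the diphosphine on a 2-aryl-substituted allyl unit cannot be derived with certainty. The (R,R) ligand is written, and its (S,S) antipode would be used unchanged if the first run showed the mirror-image cycloadduct.

Design note: methyl esters serve the later dealkoxycarbonylation, which is an SN2 attack on the ester alkyl group. The phenol is carried as a benzyl ether because hot chloride in wet DMSO and methoxide, both needed after the annulation, would strip an aryl silyl ether. The benzyl group is taken off before any benzylic alcohol or acetate exists.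

Step 1
Reactants: 1 4-methoxyphenylacetaldehyde
Product: 2 2-(4-methoxyphenyl)prop-2-enal
Conditions: 37% aq. HCHO (1.1 equiv), pyrrolidine (10 mol%), propionic acid (10 mol%), i-PrOH, 45 °C; used without storage
Reagents that add atoms: formaldehyde, C=O
Why: Organocatalytic α-methylenation (Mannich-type addition of the pyrrolidine enamine to formaldehyde followed by β-elimination of the amine) is established for unbranched aldehydes, arylacetaldehydes included, and creates no stereocentre.

Step 2
Reactants: 2 2-(4-methoxyphenyl)prop-2-enal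
Product: 3 rac-2-[1-(4-methoxyphenyl)ethenyl]oxirane
Conditions: Me3SI (1.3 equiv), KOt-Bu (1.25 equiv), DMSO/THF, 0 °C; then 2, 0 °C → rt; chromatography on Et3N-deactivated silica
Reagents that add atoms: trimethylsulfonium iodide, C[S+](C)C.[I-]
Why: Corey–Chaykovsky epoxidation: the unstabilised sulfonium methylide adds irreversibly to the carbonyl carbon of an enal rather than to its β-carbon and the betaine closes to the oxirane, which may be racemic because the annulation is stereoconvergent.

Step 3
Reactants: 4 4-(benzyloxy)benzaldehyde; 5 dimethyl malonate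
Product: 6 dimethyl 2-[4-(benzyloxy)benzylidene]malonate
Conditions: piperidine (10 mol%), AcOH (10 mol%), toluene, reflux, Dean–Stark trap
Reagents that add atoms: none
Why: Knoevenagel condensation under azeotropic removal of water is routine for aromatic aldehydes, and the two identical esters leave no alkene geometry to control.

Step 4
Reactants: 3 rac-2-[1-(4-methoxyphenyl)ethenyl]oxirane (1.5 equiv); 6 dimethyl 2-[4-(benzyloxy)benzylidene]malonate
Product: 7 dimethyl (2S,4R)-2-[4-(benzyloxy)phenyl]-4-[1-(4-methoxyphenyl)ethenyl]oxolane-3,3-dicarboxylate (2,4-cis)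
Conditions: Pd2(dba)3·CHCl3 (2.5 mol%), (1R,2R)-N,N′-bis[2-(diphenylphosphino)benzoyl]cyclohexane-1,2-diamine (7.5 mol%), toluene, 25–40 °C, 3 added by syringe pump to concentrated 6; chromatography to remove palladium and any 2,4-trans isomer
Reagents that add atoms: none
Why: Zerovalent palladium opens the strained allylic C–O bond of 3 to a 2-aryl-π-allylpalladium alkoxide, the alkoxide O1 adds reversibly to the β-carbon of 6 (O1–C2), and the malonate carbanion so released attacks the internal allyl terminus anti to the metal (C3–C4), which regenerates the catalyst. The closest known reaction type is the palladium-catalysed formal [3+2] cycloaddition of vinyl oxiranes, and of vinylcyclopropanes, with doubly activated or enone-type alkenes, including enantioselective versions with chiral diphosphines. The oxolane ring closes in a 5-exo mode on the allyl unit, the alternative attack at the CH2 terminus being a slower seven-membered closure. C4 is controlled by the ligand, because the diastereomeric π-allyl complexes from (R)- and (S)-3 interconvert by π–σ–π slippage through the unsubstituted CH2 terminus faster than they are trapped, so the racemate converges on the complex that closes faster in the chiral pocket. C2 is controlled relative to C4, because the oxa-Michael step is reversible and product formation therefore follows the Curtin–Hammett principle through the envelope in which the C2 aryl group and the C4 allyl unit are both pseudo-equatorial, that is 2,4-cis. The step needs branched regioselectivity, facial selectivity and cis selectivity, and the substrates contribute the two-atom tether O1–C5, the free CH2 allyl terminus and two identical ester groups that keep C3 non-stereogenic, so that only one unwanted diastereomer has to be separated before any later enolisation.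

Step 5
Reactants: 7 dimethyl (2S,4R)-2-[4-(benzyloxy)phenyl]-4-[1-(4-methoxyphenyl)ethenyl]oxolane-3,3-dicarboxylate
Product: 8 methyl (2R,4S)-2-[4-(benzyloxy)phenyl]-4-[1-(4-methoxyphenyl)ethenyl]oxolane-3-carboxylate (C3 epimers)
Conditions: LiCl (3 equiv), H2O (3 equiv), DMSO, 150 °C
Reagents that add atoms: none
Why: Krapcho dealkoxycarbonylation: chloride attacks the unhindered ester methyl group in an SN2 step, the carboxylate loses CO2 and water protonates the enolate, C2 and C4 stay untouched (their descriptors change only through CIP ranking), and C3 arises as an epimer mixture because protonation anti to the two cis substituents turns the ester towards them.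

Step 6
Reactants: 8 methyl (2R,4S)-2-[4-(benzyloxy)phenyl]-4-[1-(4-methoxyphenyl)ethenyl]oxolane-3-carboxylate (C3 epimers)
Product: 9 methyl (2R,3R,4S)-2-[4-(benzyloxy)phenyl]-4-[1-(4-methoxyphenyl)ethenyl]oxolane-3-carboxylate (2,3-trans, 3,4-trans)
Conditions: NaOMe (0.5 equiv), MeOH, 50 °C; AcOH quench
Reagents that add atoms: none
Why: Base-mediated epimerisation through the ester enolate is under thermodynamic control and should drain the mixture into the isomer with CO2Me trans to both the C2 aryl and the C4 alkenyl group, while loss of O1 from the enolate, the reverse of a 5-endo-trig closure, is poorly aligned.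

Step 7
Reactants: 9 methyl (2R,3R,4S)-2-[4-(benzyloxy)phenyl]-4-[1-(4-methoxyphenyl)ethenyl]oxolane-3-carboxylate
Product: 11 methyl (2R,3R,4R)-2-[4-(benzyloxy)phenyl]-4-(4-methoxybenzoyl)oxolane-3-carboxylate, via vicinal diol 10 (not isolated)
Conditions: OsO4 (2 mol%), NaIO4 (4 equiv), 2,6-lutidine (2 equiv), 1,4-dioxane/H2O 3:1, rt
Reagents that add atoms: osmium tetroxide, O=[Os](=O)(=O)=O; sodium periodate (terminal oxygen source), [Na+].[O-]I(=O)(=O)=O
Why: Lemieux–Johnson oxidation: the electron-rich 1,1-disubstituted styrene is dihydroxylated far faster than either arene is touched, periodate cleaves the diol, and lutidine keeps the medium near neutral so that the β-alkoxy ketone with its already favoured trans C4 configuration is not disturbed.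

Step 8
Reactants: 11 methyl (2R,3R,4R)-2-[4-(benzyloxy)phenyl]-4-(4-methoxybenzoyl)oxolane-3-carboxylate
Product: 12 methyl (2R,3R,4R)-2-(4-hydroxyphenyl)-4-(4-methoxybenzoyl)oxolane-3-carboxylate
Conditions: H2 (1 atm), 10% Pd/C, EtOAc, rt, stopped as soon as 11 is consumed
Reagents that add atoms: none
Why: Catalytic hydrogenolysis removes the primary benzyl aryl ether much faster than it attacks the hindered cyclic C2–O1 bond or the electron-rich aryl ketone, and it is placed here because no benzylic alcohol or acetate is present yet.

Step 9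
Reactants: 12 methyl (2R,3R,4R)-2-(4-hydroxyphenyl)-4-(4-methoxybenzoyl)oxolane-3-carboxylate
Product: 13 methyl (2R,3R,4R)-4-[(S)-hydroxy(4-methoxyphenyl)methyl]-2-(4-hydroxyphenyl)oxolane-3-carboxylate
Conditions: Zn(BH4)2 (2 equiv, ethereal stock solution), Et2O/CH2Cl2, −20 → 0 °C; water quench
Reagents that add atoms: none
Why: Chelation-controlled hydride reduction: divalent zinc bridges the ketone oxygen and ring oxygen O1 in a six-membered chelate that holds C=O syn to C4–C5, so hydride enters from the side of C4–H, anti to C3, which is also the Felkin–Anh sense (C3 as the large group) and gives (S)-Cα while the ester is left alone.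

Step 10
Reactants: 13 methyl (2R,3R,4R)-4-[(S)-hydroxy(4-methoxyphenyl)methyl]-2-(4-hydroxyphenyl)oxolane-3-carboxylate
Product: 14 4-{(2R,3S,4R)-3-(hydroxymethyl)-4-[(S)-hydroxy(4-methoxyphenyl)methyl]oxolan-2-yl}phenol
Conditions: LiAlH4 (3 equiv), THF, 0 °C → rt; aq. potassium sodium tartrate
Reagents that add atoms: none
Why: LiAlH4 reduction of the ester to the primary alcohol C9H2OH proceeds with the phenoxide and the Cα alkoxide as spectators, the trans C3/C4 relationship rules out lactonisation of 13, and no stereocentre is touched.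

Step 11
Reactants: 14 4-{(2R,3S,4R)-3-(hydroxymethyl)-4-[(S)-hydroxy(4-methoxyphenyl)methyl]oxolan-2-yl}phenol
Product: 15 4-{(2R,3S,4R)-3-(acetoxymethyl)-4-[(S)-acetoxy(4-methoxyphenyl)methyl]oxolan-2-yl}phenyl acetate
Conditions: Ac2O (5 equiv), pyridine, 4-(dimethylamino)pyridine (5 mol%), CH2Cl2, 0 °C → rt
Reagents that add atoms: acetic anhydride, CC(=O)OC(C)=O
Why: Nucleophile-catalysed acylation under basic conditions esterifies all three hydroxyl groups and avoids the acid that would ionise the 4-methoxybenzylic C–O bond.

Step 12
Reactants: 15 4-{(2R,3S,4R)-3-(acetoxymethyl)-4-[(S)-acetoxy(4-methoxyphenyl)methyl]oxolan-2-yl}phenyl acetate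
Product: 16 [(2R,3S,4R)-4-[(S)-acetoxy(4-methoxyphenyl)methyl]-2-(4-hydroxyphenyl)oxolan-3-yl]methyl acetate (CNP0231272.1)
Conditions: pyrrolidine (1.5 equiv), THF, 0 °C; pH 7 phosphate buffer
Reagents that add atoms: none
Why: Chemoselective aminolysis: the aryl acetate expels a phenoxide and reacts with a secondary amine far faster than the two alkyl acetates, which would have to expel alkoxides, so only the phenol is released and no stereocentre is at risk.

Compound list
1 | 4-methoxyphenylacetaldehyde | COc1ccc(CC=O)cc1 | starting material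
2 | 2-(4-methoxyphenyl)prop-2-enal | C=C(C=O)c1ccc(OC)cc1 | intermediate
3 | rac-2-[1-(4-methoxyphenyl)ethenyl]oxirane | C=C(c1ccc(OC)cc1)C1CO1 | intermediate
4 | 4-(benzyloxy)benzaldehyde | O=Cc1ccc(OCc2ccccc2)cc1 | starting material
5 | dimethyl malonate | COC(=O)CC(=O)OC | starting material
6 | dimethyl 2-[4-(benzyloxy)benzylidene]malonate | COC(=O)C(=Cc1ccc(OCc2ccccc2)cc1)C(=O)OC | intermediate
7 | dimethyl (2S,4R)-2-[4-(benzyloxy)phenyl]-4-[1-(4-methoxyphenyl)ethenyl]oxolane-3,3-dicarboxylate (2,4-cis) | C=C(c1ccc(OC)cc1)[C@H]2CO[C@@H](c3ccc(OCc4ccccc4)cc3)C2(C(=O)OC)C(=O)OC | intermediate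
8 | methyl (2R,4S)-2-[4-(benzyloxy)phenyl]-4-[1-(4-methoxyphenyl)ethenyl]oxolane-3-carboxylate, mixture of C3 epimers | C=C(c1ccc(OC)cc1)[C@H]2CO[C@@H](c3ccc(OCc4ccccc4)cc3)C2C(=O)OC | intermediate
9 | methyl (2R,3R,4S)-2-[4-(benzyloxy)phenyl]-4-[1-(4-methoxyphenyl)ethenyl]oxolane-3-carboxylate (all-trans) | C=C(c1ccc(OC)cc1)[C@H]2CO[C@@H](c3ccc(OCc4ccccc4)cc3)[C@@H]2C(=O)OC | intermediate
10 | methyl (2R,3R,4R)-2-[4-(benzyloxy)phenyl]-4-[1,2-dihydroxy-1-(4-methoxyphenyl)ethyl]oxolane-3-carboxylate, carbinol centre undefined | OCC(O)(c1ccc(OC)cc1)[C@H]2CO[C@@H](c3ccc(OCc4ccccc4)cc3)[C@@H]2C(=O)OC | intermediate (not isolated)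
11 | methyl (2R,3R,4R)-2-[4-(benzyloxy)phenyl]-4-(4-methoxybenzoyl)oxolane-3-carboxylate | COc1ccc(C(=O)[C@H]2CO[C@@H](c3ccc(OCc4ccccc4)cc3)[C@@H]2C(=O)OC)cc1 | intermediate
12 | methyl (2R,3R,4R)-2-(4-hydroxyphenyl)-4-(4-methoxybenzoyl)oxolane-3-carboxylate | COc1ccc(C(=O)[C@H]2CO[C@@H](c3ccc(O)cc3)[C@@H]2C(=O)OC)cc1 | intermediate
13 | methyl (2R,3R,4R)-4-[(S)-hydroxy(4-methoxyphenyl)methyl]-2-(4-hydroxyphenyl)oxolane-3-carboxylate | COc1ccc([C@@H](O)[C@H]2CO[C@@H](c3ccc(O)cc3)[C@@H]2C(=O)OC)cc1 | intermediate
14 | 4-{(2R,3S,4R)-3-(hydroxymethyl)-4-[(S)-hydroxy(4-methoxyphenyl)methyl]oxolan-2-yl}phenol | COc1ccc([C@@H](O)[C@H]2CO[C@@H](c3ccc(O)cc3)[C@@H]2CO)cc1 | intermediate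
15 | 4-{(2R,3S,4R)-3-(acetoxymethyl)-4-[(S)-acetoxy(4-methoxyphenyl)methyl]oxolan-2-yl}phenyl acetate | COc1ccc([C@@H](OC(C)=O)[C@H]2CO[C@@H](c3ccc(OC(C)=O)cc3)[C@@H]2COC(C)=O)cc1 | intermediate
16 | [(2R,3S,4R)-4-[(S)-acetoxy(4-methoxyphenyl)methyl]-2-(4-hydroxyphenyl)oxolan-3-yl]methyl acetate | COc1ccc([C@@H](OC(C)=O)[C@H]2CO[C@@H](c3ccc(O)cc3)[C@@H]2COC(C)=O)cc1 | target

Total step count: 12. Longest linear sequence: 11 (steps 1, 2 and 4–12).

Steps most likely to fail

Step 4.
- **What may go wrong:** The opened oxirane may isomerise or oligomerise before the only moderately electrophilic alkene intercepts its alkoxide. Ring closure may also show poor cis/trans or facial selectivity.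
- **Fallback:** It sets out from 4 (together with 3) and comes back at 8. It keeps the disconnection but uses a far more electrophilic cyclic malonate. 4 is condensed with 2,2-dimethyl-1,3-dioxane-4,6-dione (piperidine and AcOH, 10 mol% each, toluene, rt) to the cyclic isopropylidene arylidenemalonate F1.
- **Annulation:** F1 and 3 undergo the same palladium-catalysed annulation to the spiro adduct F2. Alkylidene derivatives of this cyclic malonate are proven partners of palladium zwitterions, also with remote stereoinduction by chiral diphosphines.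
- **Return:** Heating F2 with MeOH in pyridine (100 °C, sealed tube) opens the dioxanedione to the malonic half ester F3. F3 loses CO2 in the same flask and gives 8.

Step 6.
- **What may go wrong:** The ring may open by β-elimination of O1 from the ester enolate, or equilibration may stay incomplete.
- **Fallback:** It sets out from 8 and comes back at 9. It moves the epimerisation to the aldehyde oxidation level, where an amine base suffices.
- **Sequence:** i-Bu2AlH (1.1 equiv, toluene, −78 °C) converts 8 into the aldehyde epimer mixture F4. 1,8-Diazabicyclo[5.4.0]undec-7-ene (CH2Cl2, rt) equilibrates it to the all-trans aldehyde F5. Pinnick oxidation (NaClO2, NaH2PO4, 2-methyl-2-butene in large excess, t-BuOH/H2O) gives the carboxylic acid F6. Me3SiCHN2 (toluene/MeOH, 0 °C) then returns 9.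

Step 9.
- **What may go wrong:** Facial selectivity will be poor if zinc binds the ester carbonyl instead of O1, or if the chelate is too loose.
- **Fallback:** It sets out from 12 and comes back at 13. It replaces substrate control by catalyst control, using the Corey–Bakshi–Shibata reduction. The conditions are 1-methyl-3,3-diphenyltetrahydro-1H,3H-pyrrolo[1,2-c][1,3,2]oxazaborole (20 mol%, the enantiomer that gives 13 being chosen by trial) and BH3·SMe2, with one extra equivalent for the phenol, in THF at −20 °C.
- **Sense:** The catalyst treats the aryl group as the large substituent and has to deliver hydride in the sense that gives (S)-Cα. This is the same sense as the steric bias of the substrate.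

Further compounds
F1 | step 4 | 5-[4-(benzyloxy)benzylidene]-2,2-dimethyl-1,3-dioxane-4,6-dione | CC1(C)OC(=O)C(=Cc2ccc(OCc3ccccc3)cc2)C(=O)O1
F2 | step 4 | (1S,4R)-1-[4-(benzyloxy)phenyl]-4-[1-(4-methoxyphenyl)ethenyl]-8,8-dimethyl-2,7,9-trioxaspiro[4.5]decane-6,10-dione | C=C(c1ccc(OC)cc1)[C@H]2CO[C@@H](c3ccc(OCc4ccccc4)cc3)C25C(=O)OC(C)(C)OC5=O
F3 | step 4 | (2S,4R)-2-[4-(benzyloxy)phenyl]-3-(methoxycarbonyl)-4-[1-(4-methoxyphenyl)ethenyl]oxolane-3-carboxylic acid, C3 undefined | C=C(c1ccc(OC)cc1)[C@H]2CO[C@@H](c3ccc(OCc4ccccc4)cc3)C2(C(=O)O)C(=O)OC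
F4 | step 6 | (2R,4S)-2-[4-(benzyloxy)phenyl]-4-[1-(4-methoxyphenyl)ethenyl]oxolane-3-carbaldehyde, mixture of C3 epimers | C=C(c1ccc(OC)cc1)[C@H]2CO[C@@H](c3ccc(OCc4ccccc4)cc3)C2C=O
F5 | step 6 | (2R,3R,4S)-2-[4-(benzyloxy)phenyl]-4-[1-(4-methoxyphenyl)ethenyl]oxolane-3-carbaldehyde | C=C(c1ccc(OC)cc1)[C@H]2CO[C@@H](c3ccc(OCc4ccccc4)cc3)[C@@H]2C=O
F6 | step 6 | (2R,3R,4S)-2-[4-(benzyloxy)phenyl]-4-[1-(4-methoxyphenyl)ethenyl]oxolane-3-carboxylic acid | C=C(c1ccc(OC)cc1)[C@H]2CO[C@@H](c3ccc(OCc4ccccc4)cc3)[C@@H]2C(=O)O
F0 | step 9 | none | none
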